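# Synthesis plan for CNP0271389.1: (2R,3S)-naringenin-(3→8'')-apigenin 7''-O-sulfate

## The problem

- The target is a flavanone–flavone dimer. C3 of a naringenin unit is bonded to C8'' of an apigenin unit, and O7'' alone among six phenolic oxygens carries a sulfate.
- The linking bond joins an sp3 carbon α to the C4 ketone to an arene carbon flanked by C7''–O and C8a''–O. It is crowded and is not a biaryl bond.
- Ring C holds two adjacent stereocentres, C2 (R) and C3 (S), trans to each other. C3 is α to the ketone and benzylic, so it epimerises and the 2,3-trans isomer is the thermodynamic one. Only C2 needs absolute control, and C2 then dictates C3.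
- C2 is fragile. Its C2–O1 bond is benzylic to a para-oxygenated ring and β to the carbonyl. Strong acid can ionise it and base can open ring C by retro-oxa-Michael reaction; either erases the stereocentre.
- The aryl sulfate monoester is acid-labile. It has to be put on late, onto the only free phenol present at that moment, and then see only neutral conditions.
- The exploitable feature is the 1,5-relationship of C4 and O7'' (C4–C3–C8''–C7''–O7''). C4 can be held as the carbonyl of a five-membered benzofuran-2(3H)-one on O7''. Handing that acyl group to the phloroglucinol ring A closes ring C and frees O7''.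

## Retrosynthesis

**23 ⇐ 21 ⇐ 20 (S–O7'' bond; benzyl and carbonate C–O bonds).** The sulfate goes on last but one and all protecting groups leave by hydrogenolysis of the sodium salt 21 (through 22), so the sulfate never meets acid or base. This requires 20 to have exactly one free phenol, O7''. The forward steps must sulfate a hindered phenol and debenzylate without reducing the flavone C2''=C3'' bond or the benzylic C2–O1 bond.

**20 ⇐ 19 (C4–C4a).** Ring C is opened at the aryl ketone bond, and the acyl carbon is returned to O7'' as the lactone 19.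
- Cutting O1–C2 instead would leave a 2'-hydroxychalcone whose ring closure is reversible and would have to set C2 in an equilibrium.
- Cutting C4–C4a from a free acid would need a separate activating reagent and a separate protecting group on O7''.
- In 19 one functional group protects O7'', activates C4 as an aryl ester and marks O7'' for sulfation.
- The precursor lacks ring C. The forward step is a 6-exo Friedel–Crafts acylation that must outrun ionisation of C2–O1.

**19 ⇐ 17 (C4–O7'' acyl–oxygen bond, through 18).** The lactone is opened to a tert-butyl ester and a MOM ether on O7'', both acid-labile so that they fall together. The hydroxy acid 18 lactonises readily, so the tether costs no extra protecting-group step. The forward step must avoid base, because C3–H of 19 is acidic and β-elimination would expel the ring-A aryloxide.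

**17 ⇐ 10 + 16 (O1–C8a, the aryl–oxygen bond).** The ether is cut on the arene side, not at C2.
- Making O1–C2 by conjugate addition of phenol 11 across a C2=C3 double bond was rejected. The addition is reversible, because the adduct carries an acidic C3–H next to a good leaving group. Phloroglucinol monoethers also tend to add through carbon.
- Making O1–C2 by substitution at C2 was rejected as the main route because dehydration competes in a β-hydroxy ester.
- O–H insertion of alcohol 10 into aryne 16 never breaks the carbinol C–O bond, so C2 is retained and there is no elimination channel.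
- Aryne 16 comes from silyl triflate 15, made from phenol 11 through bromide 12. Its 3-alkoxy group must steer the oxygen to the distal carbon.

**10 ⇐ 9 (C2–H).** The carbinol is made by asymmetric transfer hydrogenation of aryl ketone 9. This is the only step that sets absolute configuration. The α-carbon of 10 needs no control because it becomes the labile C3.

**9 ⇐ 5 + 8 (C2–C3).** A crossed Claisen acylation joins the enolate of arylacetate 5 to acid chloride 8, which comes from 4-hydroxybenzoic acid 6 through 7.
- Ring B enters with its oxygen as a benzyl carbonate. This keeps the ring electron-poor, so C2–O1 does not ionise in the acidic steps, and it is removed in the final hydrogenolysis.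
- An aldol with the corresponding aldehyde would need an extra oxidation before the asymmetric reduction.

**5 ⇐ 4 ⇐ 3 ⇐ 2 ⇐ 1 (C3–C8'').** The sp3–sp2 bond is made by palladium-catalysed coupling of a zinc ester enolate with iodide 4.
- 4 comes from iodination of the fully O-alkylated flavone 3.
- O7'' is set apart at the start as a MOM ether (2), using its higher acidity in apigenin 1.
- A Claisen rearrangement of a 7-O-allyl ether would also reach C8'' but needs an oxidative degradation of the allyl group; it is kept as a fallback.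

## Roads not taken

**Alternative 1:** de novo construction of flavone ring A''.
- Cut: C8''–C8a'' and C6''–C7''. The arene is built, not bought.
- Key step: heating cyclobutenone A2 with siloxyalkyne A3 gives phenol A1 through a vinylketene, [2+2] cycloaddition, four-electron ring opening and six-electron closure.
- Merits: the allyl group that becomes the C8'' substituent and the three oxygens, each in a different state, are fixed by the pericyclic cascade. Nothing depends on selective alkylation of apigenin or on the site of iodination. In this respect it is more secure than the chosen plan.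
- Weak points: it rebuilds a commercial flavone. The pyrone ring and ring B'' still have to be added, and the ethyl ether on O5'' needs a Lewis-acid cleavage that a sulfate would not survive. The key step addresses neither the C3–C8'' bond nor the stereocentres, and the route is 8 to 10 steps longer.
- Comparison: the chosen plan sets against it two points of known flavone behaviour, namely 7-OH being the most acidic phenol and C8 being the halogenation site of 5,7-di-O-alkylflavones. It accepts these as residual risks in steps 1 and 3.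

**Alternative 2:** aryne insertion into a cinnamic acid.
- Cut: O1–C8a and C4–C4a together.
- Key step: the carboxylate of acid A5 adds to aryne 16, the same intermediate the chosen route uses. The aryl anion then attacks the acyl carbon, giving the 2'-hydroxychalcone A4. No ring closes.
- Merits: it is convergent, forms two ring-A bonds at once, uses an acid that needs no stereocentre, and reaches the full carbon skeleton several steps sooner than the chosen plan.
- Weak points: ring C must then be closed by a 6-endo oxa-Michael addition onto a trisubstituted α-aryl enone. That step is reversible, and C2 would have to be set by a chiral catalyst in an equilibrium for which this substrate class has no good model. The product can racemise through the same channel, and simple O-arylation of the acid competes with acyl transfer.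
- Comparison: the chosen plan pays with a separate reduction and an O-arylation. In return C2 is set by a ketone reduction with a well-understood model and is never again part of a reversible C–O bond formation, and the ring closure is an irreversible C–C bond formation that also unveils O7''.

**Alternative 3:** ortho-quinone methide cycloaddition.
- Cut: C3–C4 and O1–C2 in a [4+2] sense.
- Key step: a chiral Brønsted acid turns salicylaldehyde A8 (after acetalisation in situ) into a 4-methoxy ortho-quinone methide, which adds across stilbene A7 to give the 2,3-trans-4-methoxyflavan A6.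
- Merits: ring C and both stereocentres arise in one catalytic asymmetric step, which is better stereochemical economy than the chosen plan. The sulfate is placed early as a trichloroethyl diester, so its regiochemistry is trivial.
- Weak points: a 1,2-diarylethene with one hindered, electron-poor aryl group is a poor partner for ortho-quinone methides, which prefer electron-rich styrenes and enol ethers. C4 arrives at the wrong oxidation level and needs hydrolysis and oxidation next to an ionisable benzylic ether. The sulfate diester must survive Brønsted acid and later reductive unmasking.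
- Comparison: the chosen plan sets against the better convergence that C4 is delivered as the ketone directly, that every step belongs to a known reaction type, and that no sulfate is carried through acid.

Key step: step 13

Assumption: 3,5-bis(benzyloxy)phenol 11 and (2-tert-butoxy-2-oxoethyl)zinc bromide are purchased. The target is drawn as the free hydrogen sulfate, so it is released from its sodium salt 22 only in the last operation.

## Route

Step 1
Reactants: 1 apigenin
Product: 2 5-hydroxy-2-(4-hydroxyphenyl)-7-(methoxymethoxy)-4H-chromen-4-one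
Conditions: MOMCl (1.05 equiv), iPr2NEt (1.2 equiv), DMF, 0 °C
Reagents that add atoms: chloromethyl methyl ether, COCCl
Why: Williamson-type O-alkylation under limiting base; the 7-OH is the most acidic phenol of apigenin (vinylogous acid of the pyrone carbonyl), the 5-OH is chelated and the 4'-OH is less acidic, so one equivalent should go to O7.

Step 2
Reactants: 2 5-hydroxy-2-(4-hydroxyphenyl)-7-(methoxymethoxy)-4H-chromen-4-one
Product: 3 5-(benzyloxy)-2-[4-(benzyloxy)phenyl]-7-(methoxymethoxy)-4H-chromen-4-one
Conditions: BnBr (2.5 equiv), K2CO3, Bu4NI (cat.), DMF, 70 °C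
Reagents that add atoms: benzyl bromide, BrCc1ccccc1
Why: Williamson etherification; the chelated 5-OH needs the forcing conditions, and the MOM acetal is stable to base.

Step 3
Reactants: 3 5-(benzyloxy)-2-[4-(benzyloxy)phenyl]-7-(methoxymethoxy)-4H-chromen-4-one
Product: 4 5-(benzyloxy)-2-[4-(benzyloxy)phenyl]-8-iodo-7-(methoxymethoxy)-4H-chromen-4-one
Conditions: NIS (1.1 equiv), DMF, 20 °C, dark
Reagents that add atoms: N-iodosuccinimide, O=C1CCC(=O)N1I
Why: Electrophilic aromatic iodination; in 5,7-di-O-alkylated flavones C8, between O7 and the pyran oxygen, is the usual site of halogenation (a free chelated 5-OH would direct to C6), and ring B and the pyrone C3 are less nucleophilic; the acid-free conditions spare the MOM group.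

Step 4
Reactants: 4 5-(benzyloxy)-2-[4-(benzyloxy)phenyl]-8-iodo-7-(methoxymethoxy)-4H-chromen-4-one
Product: 5 tert-butyl 2-{5-(benzyloxy)-2-[4-(benzyloxy)phenyl]-7-(methoxymethoxy)-4-oxo-4H-chromen-8-yl}acetate
Conditions: BrZnCH2CO2t-Bu (2 equiv), Pd2(dba)3 (2.5 mol %), XPhos (10 mol %), THF, 50 °C
Reagents that add atoms: (2-tert-butoxy-2-oxoethyl)zinc bromide, CC(C)(C)OC(=O)C[Zn]Br
Why: Negishi-type coupling of a Reformatsky reagent with an aryl iodide; the neutral zinc enolate leaves the pyrone carbonyl alone, and the bulky biarylphosphine on zerovalent palladium is chosen for the doubly ortho-substituted iodide.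

Step 5
Reactants: 6 4-hydroxybenzoic acid
Product: 7 4-{[(benzyloxy)carbonyl]oxy}benzoic acid
Conditions: CbzCl (1.1 equiv), NaOH (2.1 equiv), H2O–acetone, 0 °C; then HCl to pH 2
Reagents that add atoms: benzyl chloroformate, O=C(Cl)OCc1ccccc1
Why: Schotten–Baumann acylation of the phenoxide; any mixed anhydride formed at the carboxylate is hydrolysed back in the aqueous base.

Step 6
Reactants: 7 4-{[(benzyloxy)carbonyl]oxy}benzoic acid
Product: 8 4-{[(benzyloxy)carbonyl]oxy}benzoyl chloride
Conditions: (COCl)2 (1.5 equiv), DMF (cat.), CH2Cl2, 0 → 20 °C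
Reagents that add atoms: oxalyl chloride, O=C(Cl)C(=O)Cl
Why: Acid chloride formation through the Vilsmeier-type chloroiminium catalyst; the aryl benzyl carbonate is inert to these conditions.

Step 7
Reactants: 5 tert-butyl 2-{5-(benzyloxy)-2-[4-(benzyloxy)phenyl]-7-(methoxymethoxy)-4-oxo-4H-chromen-8-yl}acetate; 8 4-{[(benzyloxy)carbonyl]oxy}benzoyl chloride
Product: 9 tert-butyl 2-{5-(benzyloxy)-2-[4-(benzyloxy)phenyl]-7-(methoxymethoxy)-4-oxo-4H-chromen-8-yl}-3-(4-{[(benzyloxy)carbonyl]oxy}phenyl)-3-oxopropanoate
Conditions: LiHMDS (2.1 equiv), THF, −78 °C; then 8, −78 → −40 °C; AcOH quench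
Reagents that add atoms: none
Why: Crossed Claisen C-acylation of the ester enolate by the acid chloride, which forms the C2–C3 bond; the second equivalent of base takes up the more acidic β-keto ester, and the low temperature protects the carbonate.

Step 8
Reactants: 9 tert-butyl 2-{5-(benzyloxy)-2-[4-(benzyloxy)phenyl]-7-(methoxymethoxy)-4-oxo-4H-chromen-8-yl}-3-(4-{[(benzyloxy)carbonyl]oxy}phenyl)-3-oxopropanoate
Product: 10 tert-butyl (3R)-2-{5-(benzyloxy)-2-[4-(benzyloxy)phenyl]-7-(methoxymethoxy)-4-oxo-4H-chromen-8-yl}-3-(4-{[(benzyloxy)carbonyl]oxy}phenyl)-3-hydroxypropanoate (both C2 epimers)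
Conditions: RuCl[(R,R)-TsDPEN](p-cymene) (3 mol %), HCO2H–Et3N (5:2), DMF, 35 °C
Reagents that add atoms: none
Why: Noyori–Ikariya asymmetric transfer hydrogenation of an aryl ketone with a divalent ruthenium catalyst; by analogy with aryl alkyl ketones the (R,R)-catalyst should give the (R)-carbinol, the future C2. The α-carbon epimerises through the enol and needs no control because it becomes the labile C3.

Step 9
Reactants: 11 3,5-bis(benzyloxy)phenol
Product: 12 3,5-bis(benzyloxy)-2-bromophenol
Conditions: NBS (1.0 equiv), CH2Cl2, −78 °C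
Reagents that add atoms: N-bromosuccinimide, O=C1CCC(=O)N1Br
Why: Electrophilic aromatic bromination; the two equivalent positions ortho to the hydroxyl should be favoured over the single position flanked by both benzyloxy groups, and any 4-bromo isomer would be removed by chromatography.

Step 10
Reactants: 12 3,5-bis(benzyloxy)-2-bromophenol
Product: 15 3,5-bis(benzyloxy)-2-(trimethylsilyl)phenyl trifluoromethanesulfonate, via aryl trimethylsilyl ether 13 (not isolated), via lithium 2-silylphenoxide 14 (not isolated)
Conditions: (Me3Si)2NH, THF, 65 °C; evaporate; n-BuLi, THF, −78 °C; Tf2O, −78 → 20 °C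
Reagents that add atoms: hexamethyldisilazane, C[Si](C)(C)N[Si](C)(C)C; trifluoromethanesulfonic anhydride, O=S(=O)(OS(=O)(=O)C(F)(F)F)C(F)(F)F
Why: Standard route to an ortho-silylaryl triflate: O-silylation, bromine–lithium exchange with 1,3-O→C silyl shift (retro-Brook rearrangement), and triflation of the resulting phenoxide.

Step 11
Reactants: 10 tert-butyl (3R)-2-{5-(benzyloxy)-2-[4-(benzyloxy)phenyl]-7-(methoxymethoxy)-4-oxo-4H-chromen-8-yl}-3-(4-{[(benzyloxy)carbonyl]oxy}phenyl)-3-hydroxypropanoate; 15 3,5-bis(benzyloxy)-2-(trimethylsilyl)phenyl trifluoromethanesulfonate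
Product: 17 tert-butyl (3R)-3-[3,5-bis(benzyloxy)phenoxy]-2-{5-(benzyloxy)-2-[4-(benzyloxy)phenyl]-7-(methoxymethoxy)-4-oxo-4H-chromen-8-yl}-3-(4-{[(benzyloxy)carbonyl]oxy}phenyl)propanoate (both C2 epimers), via 3,5-bis(benzyloxy)benzyne 16 (not isolated)
Conditions: KF (4 equiv), 18-crown-6 (4 equiv), THF, −20 °C; 15 (2 equiv) added slowly
Reagents that add atoms: none
Why: O–H insertion of an aliphatic alcohol into an aryne released by fluoride from the silyl triflate; the carbinol C–O bond is never broken, so the future C2 is carried over with retention and no elimination channel exists. The alkoxy group next to the aryne bond directs the oxygen nucleophile to the distal carbon, so the 3,5-bis(benzyloxy)phenyl ether is the only regioisomer expected.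

Step 12
Reactants: 17 tert-butyl (3R)-3-[3,5-bis(benzyloxy)phenoxy]-2-{5-(benzyloxy)-2-[4-(benzyloxy)phenyl]-7-(methoxymethoxy)-4-oxo-4H-chromen-8-yl}-3-(4-{[(benzyloxy)carbonyl]oxy}phenyl)propanoate
Product: 19 (9S)-9-{(R)-[3,5-bis(benzyloxy)phenoxy](4-{[(benzyloxy)carbonyl]oxy}phenyl)methyl}-5-(benzyloxy)-2-[4-(benzyloxy)phenyl]-4H-furo[2,3-h]chromene-4,8(9H)-dione (lactone between O7'' and C4; C9 is the future C3 and is labile), via hydroxy acid 18 (not isolated)
Conditions: TFA–CH2Cl2–H2O (30:68:2), 1,3,5-trimethoxybenzene (5 equiv), 0 → 20 °C; evaporate with toluene; then iPrN=C=NiPr (1.1 equiv), CH2Cl2, 0 °C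
Reagents that add atoms: none
Why: Acidolysis removes the tert-butyl ester and the MOM acetal together, and the carbodiimide closes the five-membered aryl lactone without base, which matters because base would expel the ring-A aryloxide from 19 by β-elimination. The arene trap keeps methoxymethyl and tert-butyl cations away from ring A; the carbonate-bearing ring B keeps C2–O1 from ionising in the acid. 19 is drawn as the epimer that maps onto the trans product.

Step 13
Reactants: 19 (9S)-9-{(R)-[3,5-bis(benzyloxy)phenoxy](4-{[(benzyloxy)carbonyl]oxy}phenyl)methyl}-5-(benzyloxy)-2-[4-(benzyloxy)phenyl]-4H-furo[2,3-h]chromene-4,8(9H)-dione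
Product: 20 benzyl 4-[(2R,3S)-5,7-bis(benzyloxy)-3-{5-(benzyloxy)-2-[4-(benzyloxy)phenyl]-7-hydroxy-4-oxo-4H-chromen-8-yl}-4-oxo-3,4-dihydro-2H-chromen-2-yl]phenyl carbonate
Conditions: BF3·OEt2 (4 equiv), CH2Cl2, −20 → 20 °C; aq. NaHCO3 quench
Reagents that add atoms: none
Why: Once the pyrone carbonyl has taken its share of Lewis acid, BF3 binds the aryl-lactone carbonyl, and one of the two equivalent positions ortho to O1 on the 3,5-bis(benzyloxy)phenyl ether (para to a benzyloxy group) attacks it. Rearomatisation gives a boron-bound hemiketal that collapses with loss of the O7'' aryloxide, a vinylogous carboxylate and the better leaving group, so the five-membered lactone opens as C4–C4a forms; the closest known reaction type is the Fries-type transacylation and intramolecular Friedel–Crafts acylation of phloroglucinol ethers by aryl esters and lactones. Ring C closes in a 6-exo-trig mode (nucleophile C4a, electrophile C4, carbonyl oxygen outside the new ring). No stereocentre is created: C2 is carried through because its C–O bond is not touched, and C3, now α to an aryl ketone, should settle under the acidic conditions into the 2,3-trans arrangement whatever its configuration in 19. The step needs acylation to outrun ionisation of the benzylic C2–O1 bond, and the electron-poor carbonate-bearing ring B and the adjacent Lewis-acid-bound acyl group both destabilise a cation at C2. Regiochemistry is secured by the symmetry of ring A, since the para position cannot reach C4. The aryl ketone cannot return to the lactone, and O7'' emerges as the only free phenol.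

Step 14
Reactants: 20 benzyl 4-[(2R,3S)-5,7-bis(benzyloxy)-3-{5-(benzyloxy)-2-[4-(benzyloxy)phenyl]-7-hydroxy-4-oxo-4H-chromen-8-yl}-4-oxo-3,4-dihydro-2H-chromen-2-yl]phenyl carbonate
Product: 21 sodium 5-(benzyloxy)-2-[4-(benzyloxy)phenyl]-8-[(2R,3S)-5,7-bis(benzyloxy)-2-(4-{[(benzyloxy)carbonyl]oxy}phenyl)-4-oxo-3,4-dihydro-2H-chromen-3-yl]-4-oxo-4H-chromen-7-yl sulfate
Conditions: SO3·pyridine (3 equiv), DMF, 25 °C; then aq. NaHCO3
Reagents that add atoms: sulfur trioxide pyridine complex, O=S(=O)([O-])[n+]1ccccc1; sodium hydrogencarbonate, [Na+].OC([O-])=O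
Why: O-sulfation of a phenol with an amine–sulfur trioxide complex; O7'' is the only free hydroxyl, so no regiochemical choice arises, and exchange to the sodium salt removes pyridine before the hydrogenation.

Step 15
Reactants: 21 sodium 5-(benzyloxy)-2-[4-(benzyloxy)phenyl]-8-[(2R,3S)-5,7-bis(benzyloxy)-2-(4-{[(benzyloxy)carbonyl]oxy}phenyl)-4-oxo-3,4-dihydro-2H-chromen-3-yl]-4-oxo-4H-chromen-7-yl sulfate
Product: 23 8-[(2R,3S)-5,7-dihydroxy-2-(4-hydroxyphenyl)-4-oxo-3,4-dihydro-2H-chromen-3-yl]-5-hydroxy-2-(4-hydroxyphenyl)-4-oxo-4H-chromen-7-yl hydrogen sulfate (CNP0271389.1), via sodium salt of the target 22 (not isolated)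
Conditions: H2 (1 atm), 10% Pd/C, THF–MeOH, 20 °C; filter; HCl (1.0 equiv), H2O, 0 °C; lyophilise
Reagents that add atoms: none
Why: Hydrogenolysis of the four benzyl ethers and the benzyl carbonate (which loses CO2) under neutral conditions that aryl sulfate salts, the flavone double bond and the flavanone tolerate; one equivalent of cold acid then gives the hydrogen sulfate as drawn.

## Compound list

1 | apigenin | O=c1cc(-c2ccc(O)cc2)oc2cc(O)cc(O)c12 | starting material
2 | 5-hydroxy-2-(4-hydroxyphenyl)-7-(methoxymethoxy)-4H-chromen-4-one | COCOc1cc(O)c2c(=O)cc(-c3ccc(O)cc3)oc2c1 | intermediate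
3 | 5-(benzyloxy)-2-[4-(benzyloxy)phenyl]-7-(methoxymethoxy)-4H-chromen-4-one | COCOc1cc(OCc2ccccc2)c2c(=O)cc(-c3ccc(OCc4ccccc4)cc3)oc2c1 | intermediate
4 | 5-(benzyloxy)-2-[4-(benzyloxy)phenyl]-8-iodo-7-(methoxymethoxy)-4H-chromen-4-one | COCOc1cc(OCc2ccccc2)c2c(=O)cc(-c3ccc(OCc4ccccc4)cc3)oc2c1I | intermediate
5 | tert-butyl 2-{5-(benzyloxy)-2-[4-(benzyloxy)phenyl]-7-(methoxymethoxy)-4-oxo-4H-chromen-8-yl}acetate | COCOc1cc(OCc2ccccc2)c2c(=O)cc(-c3ccc(OCc4ccccc4)cc3)oc2c1CC(=O)OC(C)(C)C | intermediate
6 | 4-hydroxybenzoic acid | O=C(O)c1ccc(O)cc1 | starting material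
7 | 4-{[(benzyloxy)carbonyl]oxy}benzoic acid | O=C(O)c1ccc(OC(=O)OCc2ccccc2)cc1 | intermediate
8 | 4-{[(benzyloxy)carbonyl]oxy}benzoyl chloride | O=C(Cl)c1ccc(OC(=O)OCc2ccccc2)cc1 | intermediate
9 | tert-butyl 2-{5-(benzyloxy)-2-[4-(benzyloxy)phenyl]-7-(methoxymethoxy)-4-oxo-4H-chromen-8-yl}-3-(4-{[(benzyloxy)carbonyl]oxy}phenyl)-3-oxopropanoate (racemic at C2) | COCOc1cc(OCc2ccccc2)c2c(=O)cc(-c3ccc(OCc4ccccc4)cc3)oc2c1C(C(=O)OC(C)(C)C)C(=O)c1ccc(OC(=O)OCc2ccccc2)cc1 | intermediate
10 | tert-butyl (3R)-2-{5-(benzyloxy)-2-[4-(benzyloxy)phenyl]-7-(methoxymethoxy)-4-oxo-4H-chromen-8-yl}-3-(4-{[(benzyloxy)carbonyl]oxy}phenyl)-3-hydroxypropanoate (both C2 epimers) | COCOc1cc(OCc2ccccc2)c2c(=O)cc(-c3ccc(OCc4ccccc4)cc3)oc2c1C(C(=O)OC(C)(C)C)[C@@H](O)c1ccc(OC(=O)OCc2ccccc2)cc1 | intermediate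
11 | 3,5-bis(benzyloxy)phenol | Oc1cc(OCc2ccccc2)cc(OCc2ccccc2)c1 | starting material
12 | 3,5-bis(benzyloxy)-2-bromophenol | Oc1cc(OCc2ccccc2)cc(OCc2ccccc2)c1Br | intermediate
13 | [3,5-bis(benzyloxy)-2-bromophenoxy]trimethylsilane | C[Si](C)(C)Oc1cc(OCc2ccccc2)cc(OCc2ccccc2)c1Br | intermediate
14 | lithium 3,5-bis(benzyloxy)-2-(trimethylsilyl)phenoxide | [Li+].[O-]c1cc(OCc2ccccc2)cc(OCc2ccccc2)c1[Si](C)(C)C | intermediate
15 | 3,5-bis(benzyloxy)-2-(trimethylsilyl)phenyl trifluoromethanesulfonate | C[Si](C)(C)c1c(OCc2ccccc2)cc(OCc2ccccc2)cc1OS(=O)(=O)C(F)(F)F | intermediate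
16 | 3,5-bis(benzyloxy)benzyne | C1#CC(OCc2ccccc2)=CC(OCc2ccccc2)=C1 | intermediate
17 | tert-butyl (3R)-3-[3,5-bis(benzyloxy)phenoxy]-2-{5-(benzyloxy)-2-[4-(benzyloxy)phenyl]-7-(methoxymethoxy)-4-oxo-4H-chromen-8-yl}-3-(4-{[(benzyloxy)carbonyl]oxy}phenyl)propanoate (both C2 epimers) | COCOc1cc(OCc2ccccc2)c2c(=O)cc(-c3ccc(OCc4ccccc4)cc3)oc2c1C(C(=O)OC(C)(C)C)[C@@H](Oc1cc(OCc2ccccc2)cc(OCc2ccccc2)c1)c1ccc(OC(=O)OCc2ccccc2)cc1 | intermediate
18 | (3R)-3-[3,5-bis(benzyloxy)phenoxy]-2-{5-(benzyloxy)-2-[4-(benzyloxy)phenyl]-7-hydroxy-4-oxo-4H-chromen-8-yl}-3-(4-{[(benzyloxy)carbonyl]oxy}phenyl)propanoic acid (both C2 epimers) | OC(=O)C(c1c(O)cc(OCc2ccccc2)c2c(=O)cc(-c3ccc(OCc4ccccc4)cc3)oc12)[C@@H](Oc1cc(OCc2ccccc2)cc(OCc2ccccc2)c1)c1ccc(OC(=O)OCc2ccccc2)cc1 | intermediate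
19 | (9S)-9-{(R)-[3,5-bis(benzyloxy)phenoxy](4-{[(benzyloxy)carbonyl]oxy}phenyl)methyl}-5-(benzyloxy)-2-[4-(benzyloxy)phenyl]-4H-furo[2,3-h]chromene-4,8(9H)-dione (flavone-fused benzofuran-2(3H)-one; C9 labile, drawn as the epimer that maps onto the trans product) | O=C1Oc2cc(OCc3ccccc3)c3c(=O)cc(-c4ccc(OCc5ccccc5)cc4)oc3c2[C@H]1[C@@H](Oc1cc(OCc2ccccc2)cc(OCc2ccccc2)c1)c1ccc(OC(=O)OCc2ccccc2)cc1 | intermediate
20 | benzyl 4-[(2R,3S)-5,7-bis(benzyloxy)-3-{5-(benzyloxy)-2-[4-(benzyloxy)phenyl]-7-hydroxy-4-oxo-4H-chromen-8-yl}-4-oxo-3,4-dihydro-2H-chromen-2-yl]phenyl carbonate | O=C1c2c(OCc3ccccc3)cc(OCc3ccccc3)cc2O[C@@H](c2ccc(OC(=O)OCc3ccccc3)cc2)[C@@H]1c1c(O)cc(OCc2ccccc2)c2c(=O)cc(-c3ccc(OCc4ccccc4)cc3)oc12 | intermediate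
21 | sodium 5-(benzyloxy)-2-[4-(benzyloxy)phenyl]-8-[(2R,3S)-5,7-bis(benzyloxy)-2-(4-{[(benzyloxy)carbonyl]oxy}phenyl)-4-oxo-3,4-dihydro-2H-chromen-3-yl]-4-oxo-4H-chromen-7-yl sulfate | O=C1c2c(OCc3ccccc3)cc(OCc3ccccc3)cc2O[C@@H](c2ccc(OC(=O)OCc3ccccc3)cc2)[C@@H]1c1c(OS(=O)(=O)[O-])cc(OCc2ccccc2)c2c(=O)cc(-c3ccc(OCc4ccccc4)cc3)oc12.[Na+] | intermediate
22 | sodium 8-[(2R,3S)-5,7-dihydroxy-2-(4-hydroxyphenyl)-4-oxo-3,4-dihydro-2H-chromen-3-yl]-5-hydroxy-2-(4-hydroxyphenyl)-4-oxo-4H-chromen-7-yl sulfate | O=C1c2c(O)cc(O)cc2O[C@@H](c2ccc(O)cc2)[C@@H]1c1c(OS(=O)(=O)[O-])cc(O)c2c(=O)cc(-c3ccc(O)cc3)oc12.[Na+] | intermediate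
23 | 8-[(2R,3S)-5,7-dihydroxy-2-(4-hydroxyphenyl)-4-oxo-3,4-dihydro-2H-chromen-3-yl]-5-hydroxy-2-(4-hydroxyphenyl)-4-oxo-4H-chromen-7-yl hydrogen sulfate (CNP0271389.1) | O=C1c2c(O)cc(O)cc2O[C@@H](c2ccc(O)cc2)[C@@H]1c1c(OS(=O)(=O)O)cc(O)c2c(=O)cc(-c3ccc(O)cc3)oc12 | target

## Step count and least certain steps

Total steps: 15. Longest linear sequence: 11 steps from apigenin (steps 1–4, 7, 8, 11–15). The acid chloride (steps 5, 6) and the aryne precursor (steps 9, 10) are side branches.

**Step 13 (key step).**
- Ionisation of the benzylic C2–O1 bond under Lewis acid may compete with acylation. That would lead to loss of the ring-A phenol or to C-alkylation of ring A, and in either case to loss of C2.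
- The aryl lactone may be too weakly activated once the two pyrone carbonyls have bound the Lewis acid.
- The product may over-react by acid-promoted cyclodehydration between the new ketone and the freshly released ortho-phenol O7''–H, giving a furan, as 2'-hydroxyisoflavanones do.
- Debenzylation at the peri O5 positions is a minor risk.
- Fallback: set out from hydroxy acid 18, obtained by stopping step 12 before the carbodiimide. Add it to excess trifluoroacetic anhydride in CH2Cl2 at 0 °C, which caps O7'' as its trifluoroacetate and turns the acid into the mixed anhydride. Intramolecular Friedel–Crafts acylation of the phloroglucinol ether ring, a known closure for 3-aryloxy-3-arylpropanoic acids, should give the 7''-O-trifluoroacetate of 20 F1. The capped phenol cannot cyclodehydrate. NaHCO3 in methanol at 0 °C removes the trifluoroacetate and the route is rejoined at 20.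

**Step 11 (aryne O-arylation).**
- Capture of the short-lived aryne by a hindered, hydrogen-bonded secondary alcohol may be slow, so the aryne is consumed by fluoride or solvent.
- Fluoride may also induce retro-aldol cleavage or attack the aryl carbonate.
- Fallback: set out from ketone 9. Reduce it with the enantiomeric catalyst RuCl[(S,S)-TsDPEN](p-cymene) to the (3S)-alcohol tert-butyl (3S)-2-{5-(benzyloxy)-2-[4-(benzyloxy)phenyl]-7-(methoxymethoxy)-4-oxo-4H-chromen-8-yl}-3-(4-{[(benzyloxy)carbonyl]oxy}phenyl)-3-hydroxypropanoate F2. Couple F2 with phenol 11 under Mitsunobu conditions (PPh3, DIAD, toluene, 0 °C). Substitution with inversion returns to 17.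
- This replaces aryl transfer to oxygen by SN2 at carbon. Its own liability is competing dehydration of the β-hydroxy ester, which is why it is not the first choice.

**Step 4 (coupling at the hindered iodide).**
- Transmetalation and reductive elimination at the doubly ortho-substituted carbon may be slow, leading to protodeiodination or decay of the zinc enolate.
- Fallback: set out from iodide 4.
  - Stille allylation (allyltributylstannane, Pd(PPh3)4, toluene, 100 °C) gives the 8-allyl flavone F3.
  - Lemieux–Johnson cleavage (OsO4 cat., NaIO4, 2,6-lutidine, dioxane–water) gives the arylacetaldehyde F4.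
  - Pinnick oxidation (NaClO2, NaH2PO4, 2-methyl-2-butene) gives the arylacetic acid F5.
  - Esterification with Boc2O, DMAP and tert-butanol returns to 5.
- The C8''–C3 bond is then made by allyl transfer and oxidative degradation instead of enolate coupling.

**Step 8 (asymmetric transfer hydrogenation).**
- Hydride transfer to a ketone flanked by a crowded, partly enolised α-carbon may be slow or poorly face-selective.
- Fallback: set out from ester 5.
  - 4-Hydroxybenzaldehyde and benzyl chloroformate (Et3N, CH2Cl2) give benzyl 4-formylphenyl carbonate F6.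
  - Aldol addition of the lithium enolate of 5 to F6 (LiHMDS, THF, −78 °C, cold quench) gives the racemic β-hydroxy ester F7.
  - Preparative chromatography on a chiral stationary phase separates the (3R) isomers, which are 10, where the route is rejoined.
- Absolute configuration then comes from resolution, not from catalysis, at the cost of half the material.

## Further compounds

F1 | step 13 | benzyl 4-[(2R,3S)-5,7-bis(benzyloxy)-3-{5-(benzyloxy)-2-[4-(benzyloxy)phenyl]-4-oxo-7-[(trifluoroacetyl)oxy]-4H-chromen-8-yl}-4-oxo-3,4-dihydro-2H-chromen-2-yl]phenyl carbonate | O=C1c2c(OCc3ccccc3)cc(OCc3ccccc3)cc2O[C@@H](c2ccc(OC(=O)OCc3ccccc3)cc2)[C@@H]1c1c(OC(=O)C(F)(F)F)cc(OCc2ccccc2)c2c(=O)cc(-c3ccc(OCc4ccccc4)cc3)oc12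
F2 | step 11 | tert-butyl (3S)-2-{5-(benzyloxy)-2-[4-(benzyloxy)phenyl]-7-(methoxymethoxy)-4-oxo-4H-chromen-8-yl}-3-(4-{[(benzyloxy)carbonyl]oxy}phenyl)-3-hydroxypropanoate (both C2 epimers) | COCOc1cc(OCc2ccccc2)c2c(=O)cc(-c3ccc(OCc4ccccc4)cc3)oc2c1C(C(=O)OC(C)(C)C)[C@H](O)c1ccc(OC(=O)OCc2ccccc2)cc1
F3 | step 4 | 8-allyl-5-(benzyloxy)-2-[4-(benzyloxy)phenyl]-7-(methoxymethoxy)-4H-chromen-4-one | COCOc1cc(OCc2ccccc2)c2c(=O)cc(-c3ccc(OCc4ccccc4)cc3)oc2c1CC=C
F4 | step 4 | 2-{5-(benzyloxy)-2-[4-(benzyloxy)phenyl]-7-(methoxymethoxy)-4-oxo-4H-chromen-8-yl}acetaldehyde | COCOc1cc(OCc2ccccc2)c2c(=O)cc(-c3ccc(OCc4ccccc4)cc3)oc2c1CC=O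
F5 | step 4 | 2-{5-(benzyloxy)-2-[4-(benzyloxy)phenyl]-7-(methoxymethoxy)-4-oxo-4H-chromen-8-yl}acetic acid | COCOc1cc(OCc2ccccc2)c2c(=O)cc(-c3ccc(OCc4ccccc4)cc3)oc2c1CC(=O)O
F6 | step 8 | benzyl 4-formylphenyl carbonate | O=Cc1ccc(OC(=O)OCc2ccccc2)cc1
F7 | step 8 | tert-butyl 2-{5-(benzyloxy)-2-[4-(benzyloxy)phenyl]-7-(methoxymethoxy)-4-oxo-4H-chromen-8-yl}-3-(4-{[(benzyloxy)carbonyl]oxy}phenyl)-3-hydroxypropanoate (racemic; all stereoisomers) | COCOc1cc(OCc2ccccc2)c2c(=O)cc(-c3ccc(OCc4ccccc4)cc3)oc2c1C(C(=O)OC(C)(C)C)C(O)c1ccc(OC(=O)OCc2ccccc2)cc1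
A1 | alternative 1 | 2-allyl-5-ethoxy-3-(triisopropylsilyloxy)phenol | C=CCc1c(O)cc(OCC)cc1O[Si](C(C)C)(C(C)C)C(C)C
A2 | alternative 1 | 3-ethoxycyclobut-2-en-1-one | CCOC1=CC(=O)C1
A3 | alternative 1 | triisopropyl(pent-4-en-1-yn-1-yloxy)silane | C=CCC#CO[Si](C(C)C)(C(C)C)C(C)C
A4 | alternative 2 | 2'-hydroxy-4',6'-bis(benzyloxy)-α-(flavon-8-yl)chalcone | O=C(c1c(O)cc(OCc2ccccc2)cc1OCc1ccccc1)/C(=C/c1ccc(OCc2ccccc2)cc1)c1c(OCOC)cc(OCc2ccccc2)c2c(=O)cc(-c3ccc(OCc4ccccc4)cc3)oc12
A5 | alternative 2 | (E)-2-{5-(benzyloxy)-2-[4-(benzyloxy)phenyl]-7-(methoxymethoxy)-4-oxo-4H-chromen-8-yl}-3-[4-(benzyloxy)phenyl]acrylic acid | OC(=O)/C(=C/c1ccc(OCc2ccccc2)cc1)c1c(OCOC)cc(OCc2ccccc2)c2c(=O)cc(-c3ccc(OCc4ccccc4)cc3)oc12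
A6 | alternative 3 | 2,3-trans-4-methoxyflavan carrying the 7''-O-(trichloroethyl sulfate) flavone at C3 | CO[C@H]1c2c(OCc3ccccc3)cc(OCc3ccccc3)cc2O[C@@H](c2ccc(OCc3ccccc3)cc2)[C@@H]1c1c(OS(=O)(=O)OCC(Cl)(Cl)Cl)cc(OCc2ccccc2)c2c(=O)cc(-c3ccc(OCc4ccccc4)cc3)oc12
A7 | alternative 3 | 5-(benzyloxy)-2-[4-(benzyloxy)phenyl]-8-[(E)-4-(benzyloxy)styryl]-4-oxo-4H-chromen-7-yl 2,2,2-trichloroethyl sulfate | O=S(=O)(OCC(Cl)(Cl)Cl)Oc1cc(OCc2ccccc2)c2c(=O)cc(-c3ccc(OCc4ccccc4)cc3)oc2c1/C=C/c1ccc(OCc2ccccc2)cc1
A8 | alternative 3 | 2,4-bis(benzyloxy)-6-hydroxybenzaldehyde | O=Cc1c(O)cc(OCc2ccccc2)cc1OCc1ccccc1
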